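**Two balances.** In this closed flask, starting material, dormant form, product and the bound forms together stay equal to the charge, and whatever has left starting material counts as reacted. Precatalyst and the catalyst forms made from it likewise stay equal to the precatalyst charge.

starting material 1.0 M; precatalyst 50 mM

    precatalyst → free catalyst (k1 = 0.0320 min⁻¹)
    starting material + free catalyst → catalyst intermediate A (k2 = 160 M⁻¹ min⁻¹)
    catalyst intermediate B → free catalyst + product (k3 = 1.20 min⁻¹)
    catalyst intermediate A ⇌ catalyst intermediate B (K4 = 0.88, k4 = 3.44 min⁻¹)
    starting material ⇌ dormant form (K5 = 1.48, k5 = 0.178 min⁻¹)

- the form that holds most of the catalyst when 10 % of the starting material are converted (catalyst intermediate B / precatalyst / free catalyst / catalyst intermediate A)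
- its share of the catalyst then
- factor on the rate of making product when 10 % of the starting material are converted if precatalyst is charged twice over
- factor on the rate when 10 % of the starting material are converted if precatalyst is charged at 5.0 mM instead

**Opening rate.** Starting material first leaves for the dormant form at 0.178 min⁻¹, as a fraction of its charge. Precatalyst releases free catalyst at 0.00160 min⁻¹ in the same measure, so the dormant exchange runs faster, and the reckoning here rests on that exchange.

**The slowing.** At the mark of 10 % conversion, loss of starting material cuts the forward rate of the exchange to 90.0 % of its opening value, and the back step brings the net rate to 83.2 % of it. The exchange by itself heads for a dormant fraction of 59.7 %, which is higher than the mark, so in this reckoning the flask passes the mark on the way there.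

**Dormant clock.** The dormant clock, the time the exchange by itself takes to reach the mark, 0.615 min, contains no precatalyst term. It is shorter than the precatalyst lifetime of 31.2 min, so this reckoning leaves 98.1 % of the catalyst as precatalyst, an off-cycle form and no resting state. With the clock held, this reckoning takes the rate of making product to follow the charge, which gives a factor 2 for the doubled charge and 0.100 for 5.0 mM.

**Forecast and flask.** The forecast gives precatalyst at 98.1 % with factors 1.97 and 0.101, which differ from the factors above, its ground for the first being that “Doubling the charge shortens” the time.

The simulation gives precatalyst at 98.1 %, with factors 1.97 and 0.101. In this flask the mark is reached at 0.608 min, against a dormant clock of 0.615 min. In the flask with twice the precatalyst the clock stays the same, and the time to the mark there changes by a factor 0.989.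

All constants were drawn at random within sensible limits; the rest is arithmetic.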